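**Plan**

Cuts, in retrosynthetic order: C16–OH and C16=C17 (hydration and methylenation of a 16-ketone); C13–C16, redrawn as C12–C16 (radical 1,2-acyl shift); C8–C14 and C12–C13 (Diels–Alder); C4–C18; C4–C5 and C1–C10 (ring A annulation); C6–C7 and C10–C20 (two acylations of a 2-indanone).
Enabling feature: once C16 is bonded to C12 instead of C13, atoms C8, C15, C16, C12, C11 and C9 form a six-membered carbocycle. It can be a guaiacol ring, with the phenol oxygen as the C16 oxygen and OMe on C15. C13–C14 is then a two-carbon dienophile that makes C8 quaternary, and the C7 carboxyl on C6 lies cis to C15 on the β face of ring B, so it can be tied to C15 as a γ-lactone ketal.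
Forward ring order: arene plus ring B (indanone), then ring A (Michael addition and Knoevenagel closure), then ring C inside a bicyclo[2.2.2]octenone (key step), then ring D by moving C16 from C12 to C13.
Stereochemistry, part 1: C10 comes from a cinchona-catalysed Michael addition and is the only centre set from outside. C5 and C6 come from hydrogenation anti to the C20 ester, then epimerisation at C6. C4 comes from methylation anti to C20, and C3 from a bulky hydride.
Stereochemistry, part 2: C8 (with C12 and C13) is fixed by the lactone tether in the cycloaddition, C9 by hydrogenation anti to C20, and C16 by exo capture of O2.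

Key step: step 18

Numbering and faces: gibberellane numbering is used throughout. β is the face of H5 and H9; α is the face of C20.
Catalyst: the cinchona pseudoenantiomer in step 9 is the one that gives the (R)-configured C10 centre drawn.
Remark: 8, 9 and 14 are drawn as keto tautomers; C6 in 9 and 14 (and C10 in 8 and 9) is configurationally labile and left undefined.

**Step 1**
Reactants: 1 4,5-dimethoxy-1-indanone
Product: 2 5-hydroxy-4-methoxy-1-indanone
Conditions: EtSNa (1.5 equiv), DMF, 110 °C; then 1 M HCl
Reagents that add atoms: none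
Why: Thiolate SN2 dealkylation of an aryl methyl ether goes at the 5-methoxy group, because only its phenoxide is conjugated with the para ketone, while the 4-methoxy group (later the C15 OMe) is meta to it.

**Step 2**
Reactants: 2 5-hydroxy-4-methoxy-1-indanone
Product: 3 4-methoxy-5-(methoxymethoxy)-1-indanone
Conditions: MOMCl, i-Pr2NEt, CH2Cl2, 0 °C to rt
Reagents that add atoms: chloromethyl methyl ether, COCCl
Why: Williamson-type O-alkylation gives an acetal ether that survives hydride, strong base and hydrogenation and is later removed together with the tert-butyl ester.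

**Step 3**
Reactants: 3 4-methoxy-5-(methoxymethoxy)-1-indanone
Product: 5 7-methoxy-6-(methoxymethoxy)-1H-indene, via indanol 4 (not isolated)
Conditions: NaBH4, MeOH, 0 °C; evaporate; PPTS (10 mol %), toluene, 80 °C
Reagents that add atoms: none
Why: Borohydride reduction followed by E1 dehydration is easy because the benzylic cation is para to the MOM oxygen, and the stereocentre of 4 disappears at once.

**Step 4**
Reactants: 5 7-methoxy-6-(methoxymethoxy)-1H-indene
Product: 7 4-methoxy-5-(methoxymethoxy)-2-indanone, via epoxide 6 (not isolated)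
Conditions: dimethyldioxirane, acetone–CH2Cl2, 0 °C; then MgBr2·OEt2 (10 mol %), 0 °C
Reagents that add atoms: dimethyldioxirane, CC1(C)OO1
Why: Neutral epoxidation and Meinwald rearrangement: the epoxide opens at the benzylic carbon and a 1,2-hydride shift places the carbonyl on C5.

**Step 5**
Reactants: 7 4-methoxy-5-(methoxymethoxy)-2-indanone
Product: 8 methyl 4-methoxy-5-(methoxymethoxy)-2-oxoindane-1-carboxylate
Conditions: NaH, (MeO)2CO, THF, reflux; then 1 M HCl
Reagents that add atoms: dimethyl carbonate, COC(=O)OC
Why: Claisen-type carbomethoxylation under equilibrating conditions should settle on the enolate whose ester lies beside H11 and not beside the C15 methoxy group, so the new carbon is C20 on C10.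

**Step 6**
Reactants: 8 methyl 4-methoxy-5-(methoxymethoxy)-2-oxoindane-1-carboxylate
Product: 9 3-tert-butyl 1-methyl 4-methoxy-5-(methoxymethoxy)-2-oxoindane-1,3-dicarboxylate
Conditions: LiN(i-Pr)2 (3.2 equiv), THF, −78 to 0 °C; Boc2O, −78 °C; then cold 1 M HCl
Reagents that add atoms: di-tert-butyl dicarbonate, CC(C)(C)OC(=O)OC(=O)OC(C)(C)C
Why: γ-Acylation of a β-keto ester dianion: the second, more reactive carbanion is C6, so C7 enters there as a tert-butyl ester that stays distinguishable from C20.

**Step 7**
Reactants: 10 methyl acetate; 11 acrolein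
Product: 12 methyl 3-hydroxypent-4-enoate (racemic)
Conditions: LiN(i-Pr)2, THF, −78 °C; then 11; then 1 M HCl
Reagents that add atoms: none
Why: Directed aldol addition of the ester lithium enolate to the aldehyde carbon of acrolein; the carbinol centre is oxidised away in the next step.

**Step 8**
Reactants: 12 methyl 3-hydroxypent-4-enoate
Product: 13 methyl 3-oxopent-4-enoate
Conditions: Dess–Martin periodinane, CH2Cl2, 0 °C; used at once
Reagents that add atoms: none
Why: Dess–Martin oxidation of the allylic alcohol under neutral conditions gives the polymerisation-prone vinyl ketone without acid or base.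

**Step 9**
Reactants: 9 3-tert-butyl 1-methyl 4-methoxy-5-(methoxymethoxy)-2-oxoindane-1,3-dicarboxylate; 13 methyl 3-oxopent-4-enoate
Product: 14 3-tert-butyl 1-methyl (1R)-4-methoxy-5-(methoxymethoxy)-1-(5-methoxy-3,5-dioxopentyl)-2-oxoindane-1,3-dicarboxylate (C20 ester α on quaternary C10)
Conditions: 9-O-(phenanthren-9-yl)cupreine or 9-O-(phenanthren-9-yl)cupreidine (10 mol %, the pseudoenantiomer that gives the (1R)-adduct), CH2Cl2, −20 °C
Reagents that add atoms: none
Why: Enantioselective Michael addition of a cyclic β-keto ester to a vinyl ketone under bifunctional cinchona catalysis forms C1–C10; C6 is shut off by its tert-butyl ester and the C15 methoxy group, and the catalyst-bound enolate is attacked on one face, which sets C10.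

**Step 10**
Reactants: 14 Michael adduct
Product: 15 9-tert-butyl 1,4a-dimethyl 2-hydroxy-8-methoxy-7-(methoxymethoxy)-3,4-dihydro-4aH-fluorene-1,4a,9-tricarboxylate (dienol C3(OH)=C4–C5=C6, C20 ester α)
Conditions: piperidine (20 mol %), AcOH (20 mol %), 4 Å molecular sieves, toluene, 80 °C
Reagents that add atoms: none
Why: Intramolecular Knoevenagel condensation, the closing half of a Robinson-type annulation, joins the active methylene C4 to the C5 ketone and closes six-membered ring A; loss of water is driven by conjugation of the new diene with the arene and both esters.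

**Step 11**
Reactants: 15 tricyclic dienol
Product: 16 trans-fused β-keto ester (enol form) with H5β and H6β, that is, C7 ester α
Conditions: H2 (50 bar), 10% Pd/C, EtOAc–AcOH, 40 °C
Reagents that add atoms: none
Why: Heterogeneous syn hydrogenation of the tetrasubstituted indene bond C5=C6: the flat π system should adsorb by its β face, opposite the C20 ester that stands perpendicular on C10, so both hydrogens arrive β and the A/B fusion becomes trans.

**Step 12**
Reactants: 16 trans-fused β-keto ester
Product: 17 3-ketone with quaternary C4 (C18 methyl β, C19 ester α) and C7 ester still α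
Conditions: K2CO3, MeI, acetone, rt to 40 °C
Reagents that add atoms: iodomethane, CI
Why: C-Alkylation of the β-keto ester enolate: the α face of C4 is closed by the axial C20 ester and by the α-oriented C7 ester, so MeI comes from the β face and leaves C18 equatorial and C19 axial.

**Step 13**
Reactants: 17 ketone with α C7 ester
Product: 18 ketone with C7 ester β and H6α
Conditions: DBU (1 equiv), toluene, 80 °C
Reagents that add atoms: none
Why: Base-mediated epimerisation of the arylacetic ester centre: relief of the syn contact between the α C7 ester and axial C19 drives C6 to the isomer that is trans to C4.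

**Step 14**
Reactants: 18 ketone
Product: 19 3β-alcohol
Conditions: LiBH(s-Bu)3, THF, −78 to −40 °C; then 1 M HCl to pH 5
Reagents that add atoms: none
Why: A bulky trialkylborohydride attacks the cyclohexanone along the equatorial direction, avoiding axial H1 and H5, which gives the axial 3β-alcohol as with other 4,4-disubstituted 3-ketones.

**Step 15**
Reactants: 19 3β-alcohol
Product: 20 3β-acetate
Conditions: Ac2O, DMAP, pyridine, 40 °C
Reagents that add atoms: acetic anhydride, CC(=O)OC(C)=O
Why: DMAP-catalysed acetylation masks the hindered alcohol against the basic ylide of step 22 and against retro-aldol cleavage.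

**Step 16**
Reactants: 20 3β-acetate
Product: 21 hexahydrofluorene guaiacol with free C7 acid (C16 OH, C15 OMe, C19 and C20 methyl esters, 3β-OAc)
Conditions: CF3CO2H–CH2Cl2 (1:3), trace H2O, 0 °C to rt
Reagents that add atoms: none
Why: Acidolysis removes the tert-butyl ester as isobutene (E1) and hydrolyses the MOM acetal in one operation, while the methyl esters and the acetate are inert.

**Step 17**
Reactants: 22 acryloyl chloride; 23 N-hydroxyphthalimide
Product: 24 N-(acryloyloxy)phthalimide
Conditions: Et3N, CH2Cl2, 0 °C
Reagents that add atoms: none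
Why: O-Acylation of the N-hydroxy imide gives an acrylate whose activating group is also the later radical precursor.

**Step 18**
Reactants: 21 guaiacol acid; 24 N-(acryloyloxy)phthalimide
Product: 26 bicyclo[2.2.2]octenone adduct (C8–C14 and C12–C13 formed, C9=C11, C16 ketone, C15 bearing α OMe and the β lactone oxygen of C7, C13 phthalimidoyl ester endo), via lactone ketal dienone 25 (not isolated)
Conditions: PhI(OAc)2 (1.1 equiv), CH2Cl2, −40 to 0 °C; then 24 (5 equiv), BHT (cat.), toluene, 70 °C
Reagents that add atoms: none
Why: Ligand exchange of the phenol on PhI(OAc)2 and loss of PhI make C15 electrophilic, and the C7 carboxyl on the β face of C6 closes onto it (5-exo attack, γ-lactone) to give the 6-acyloxy-6-methoxycyclohexa-2,4-dienone 25, an intramolecular Wessely-type ortho-acyloxylation of a guaiacol. The diene C8=C9–C11=C12 then adds 24 in a concerted suprafacial [4+2] cycloaddition that forms C8–C14 and C12–C13 and closes six-membered ring C (C8, C9, C11, C12, C13, C14) inside a bicyclo[2.2.2]octenone; the closest known reactions are the trappings of masked o-benzoquinones and o-quinol acetates by acrylates. Regioselectivity follows the polarisation of such dienones, which put the carbonyl-bearing dienophile carbon next to the bridgehead α to the ketone, so C13 binds C12 and the CH2 group binds hindered C8. C15 is fixed because the acid reaches only the β face; C8 and C12 are fixed because ring B and the lactone share the C6–C8 bond and must end as a cis-bicyclo[3.3.0]octane, so C14 can enter only on the face of H6 (α) although the C20 ester also lies there; C13 follows the endo rule and is erased in step 19. The required facial selectivity therefore rests on the tether and not on sterics alone, release of angle strain at C8 should speed the addition, and the substituents on C8 and C9 hold back dimerisation of 25.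

**Step 19**
Reactants: 26 bicyclo[2.2.2]octenone adduct
Product: 27 bicyclo[3.2.1]octenone (C16 now on C13, C9=C11, lactone ketal at C15 intact)
Conditions: Ru(bpy)3(PF6)2 (1 mol %), diethyl 2,6-dimethyl-1,4-dihydropyridine-3,5-dicarboxylate (1.5 equiv), CH2Cl2 (0.005 M), blue LEDs, rt
Reagents that add atoms: none
Why: Photoredox decarboxylation of the N-acyloxyphthalimide releases the C13 radical, which adds to the neighbouring C16 carbonyl (3-exo) and reopens by cleavage of C12–C16 to the C12–C11–C9 allyl radical, the radical 1,2-acyl shift known to turn bicyclo[2.2.2]octenones into bicyclo[3.2.1]octenones; high dilution and a weak hydrogen donor give the shift time, hydrogen is taken up at the less hindered C12, and the cage holds C13 in the required configuration.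

**Step 20**
Reactants: 27 bicyclo[3.2.1]octenone lactone ketal
Product: 28 16-ketone with C15H2 and free C7 acid
Conditions: SmI2 (6 equiv), THF–MeOH, −78 to 0 °C
Reagents that add atoms: none
Why: Divalent samarium cleaves C–O bonds α to a ketone (reductive α-deoxygenation through ketyl and samarium enolate): first the lactone oxygen, which frees the C7 acid, then the methoxy group, without touching the esters or the alkene.

**Step 21**
Reactants: 28 unsaturated keto acid
Product: 29 saturated keto acid with H9β
Conditions: H2 (60 bar), 10% Pd/C, EtOAc, 50 °C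
Reagents that add atoms: none
Why: Heterogeneous syn hydrogenation of the trisubstituted C9=C11 bond: the α face is closed by the axial C20 ester on C10 and by C14, so hydrogen, helped by adsorption of the β-oriented C7 acid, should reach C9 from the β face.

**Step 22**
Reactants: 29 saturated keto acid
Product: 30 16-methylene acid
Conditions: Ph3PCH3Br, KOt-Bu (4 equiv each), THF, 0 °C to rt
Reagents that add atoms: methyltriphenylphosphonium bromide, C[P+](c1ccccc1)(c1ccccc1)c1ccccc1.[Br-]
Why: Wittig methylenation of the unhindered cyclopentanone carbonyl C16 brings in C17; one equivalent of ylide is spent on the C7 acid, whose carboxylate is inert, and the esters do not react at this temperature.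

**Step 23**
Reactants: 30 16-methylene acid
Product: 31 16-hydroxy-16-methyl acid (OH exo, on the side of C14; methyl endo)
Conditions: Co(acac)2 (20 mol %), PhSiH3, O2 (1 atm), THF, rt
Reagents that add atoms: dioxygen, O=O
Why: Mukaiyama hydration (hydrogen atom transfer to C17, then capture of O2) is Markovnikov, and the tertiary C16 radical is trapped on the exo face of ring D because the endo face is covered by the C11–C12 bridge, which gives the hydroxyl exo and the methyl endo as in the target.

**Step 24**
Reactants: 31 16-hydroxy-16-methyl acid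
Product: 33 CNP0183110.3, via 3-O-acetyl triacid 32 (not isolated)
Conditions: EtSNa (12 equiv), DMF, 90 °C; then 2 M aq NaOH, MeOH, 40 °C; then 1 M HCl
Reagents that add atoms: none
Why: Thiolate SN2 attack on the methyl groups frees the two hindered tertiary acids without needing access to their shielded carbonyl carbons, and the acetate is saponified only afterwards, when C19 is a carboxylate that no longer allows retro-aldol epimerisation at C3.

**Compound list**

1 | 4,5-dimethoxy-1-indanone | COc1ccc2C(=O)CCc2c1OC | starting material
2 | 5-hydroxy-4-methoxy-1-indanone | Oc1ccc2C(=O)CCc2c1OC | intermediate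
3 | 4-methoxy-5-(methoxymethoxy)-1-indanone | COCOc1ccc2C(=O)CCc2c1OC | intermediate
4 | 4-methoxy-5-(methoxymethoxy)indan-1-ol (racemic, not isolated) | COCOc1ccc2C(O)CCc2c1OC | intermediate
5 | 7-methoxy-6-(methoxymethoxy)-1H-indene | COCOc1ccc2C=CCc2c1OC | intermediate
6 | 2,3-epoxy-7-methoxy-6-(methoxymethoxy)indane (racemic, not isolated) | COCOc1ccc2C3OC3Cc2c1OC | intermediate
7 | 4-methoxy-5-(methoxymethoxy)-2-indanone | COCOc1ccc2CC(=O)Cc2c1OC | intermediate
8 | methyl 4-methoxy-5-(methoxymethoxy)-2-oxoindane-1-carboxylate (labile centre) | COCOc1ccc2C(C(=O)OC)C(=O)Cc2c1OC | intermediate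
9 | 3-tert-butyl 1-methyl 4-methoxy-5-(methoxymethoxy)-2-oxoindane-1,3-dicarboxylate (labile centres) | COCOc1ccc2C(C(=O)OC)C(=O)C(C(=O)OC(C)(C)C)c2c1OC | intermediate
10 | methyl acetate | CC(=O)OC | starting material
11 | acrolein | C=CC=O | starting material
12 | methyl 3-hydroxypent-4-enoate (racemic) | C=CC(O)CC(=O)OC | intermediate
13 | methyl 3-oxopent-4-enoate | C=CC(=O)CC(=O)OC | intermediate
14 | Michael adduct, C10 quaternary (R), C20 ester α, C6 labile | O=C1C(C(=O)OC(C)(C)C)c2c(OC)c(OCOC)ccc2[C@]1(C(=O)OC)CCC(=O)CC(=O)OC | intermediate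
15 | tricyclic dienol, C3(OH)=C4(CO2Me)–C5=C6(CO2t-Bu) | OC1=C(C(=O)OC)C2=C(C(=O)OC(C)(C)C)c3c(OC)c(OCOC)ccc3[C@]2(C(=O)OC)CC1 | intermediate
16 | trans-fused β-keto ester (enol), H5β, H6β | OC1=C(C(=O)OC)[C@H]2[C@@H](C(=O)OC(C)(C)C)c3c(OC)c(OCOC)ccc3[C@]2(C(=O)OC)CC1 | intermediate
17 | 3-ketone, C18 β, C19 α, C7 ester α | C[C@]1(C(=O)OC)[C@H]2[C@@H](C(=O)OC(C)(C)C)c3c(OC)c(OCOC)ccc3[C@]2(C(=O)OC)CCC1=O | intermediate
18 | 3-ketone, C7 ester β | C[C@]1(C(=O)OC)[C@H]2[C@H](C(=O)OC(C)(C)C)c3c(OC)c(OCOC)ccc3[C@]2(C(=O)OC)CCC1=O | intermediate
19 | 3β-alcohol | C[C@]1(C(=O)OC)[C@H]2[C@H](C(=O)OC(C)(C)C)c3c(OC)c(OCOC)ccc3[C@]2(C(=O)OC)CC[C@@H]1O | intermediate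
20 | 3β-acetate | C[C@]1(C(=O)OC)[C@H]2[C@H](C(=O)OC(C)(C)C)c3c(OC)c(OCOC)ccc3[C@]2(C(=O)OC)CC[C@@H]1OC(C)=O | intermediate
21 | hexahydrofluorene guaiacol, free C7 acid | C[C@]1(C(=O)OC)[C@H]2[C@H](C(=O)O)c3c(OC)c(O)ccc3[C@]2(C(=O)OC)CC[C@@H]1OC(C)=O | intermediate
22 | acryloyl chloride | C=CC(=O)Cl | starting material
23 | N-hydroxyphthalimide | ON1C(=O)c2ccccc2C1=O | starting material
24 | N-(acryloyloxy)phthalimide | C=CC(=O)ON1C(=O)c2ccccc2C1=O | intermediate
25 | lactone ketal dienone (C15: OMe α, lactone O β; not isolated) | C[C@]1(C(=O)OC)[C@H]2[C@@H]3C(=O)O[C@]4(OC)C(=O)C=CC(=C34)[C@]2(C(=O)OC)CC[C@@H]1OC(C)=O | intermediate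
26 | bicyclo[2.2.2]octenone adduct | C[C@]1(C(=O)OC)[C@H]2[C@H](C(=O)O5)[C@@]34C[C@@H](C(=O)ON6C(=O)c7ccccc7C6=O)[C@@H](C=C3[C@]2(C(=O)OC)CC[C@@H]1OC(C)=O)C(=O)[C@]45OC | intermediate
27 | bicyclo[3.2.1]octenone lactone ketal | C[C@]1(C(=O)OC)[C@H]2[C@H](C(=O)O5)[C@@]34C[C@@H](CC=C3[C@]2(C(=O)OC)CC[C@@H]1OC(C)=O)C(=O)[C@]45OC | intermediate
28 | 16-ketone, C9=C11, free C7 acid | C[C@]1(C(=O)OC)[C@H]2[C@H](C(=O)O)[C@@]34C[C@@H](CC=C3[C@]2(C(=O)OC)CC[C@@H]1OC(C)=O)C(=O)C4 | intermediate
29 | 16-ketone, H9β | C[C@]1(C(=O)OC)[C@H]2[C@H](C(=O)O)[C@@]34C[C@@H](CC[C@H]3[C@]2(C(=O)OC)CC[C@@H]1OC(C)=O)C(=O)C4 | intermediate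
30 | 16-methylene acid | C[C@]1(C(=O)OC)[C@H]2[C@H](C(=O)O)[C@@]34C[C@@H](CC[C@H]3[C@]2(C(=O)OC)CC[C@@H]1OC(C)=O)C(=C)C4 | intermediate
31 | 16-hydroxy-16-methyl acid | C[C@]1(C(=O)OC)[C@H]2[C@H](C(=O)O)[C@@]34C[C@@H](CC[C@H]3[C@]2(C(=O)OC)CC[C@@H]1OC(C)=O)[C@](C)(O)C4 | intermediate
32 | 3-O-acetyl triacid (not isolated) | C[C@]1(C(=O)O)[C@H]2[C@H](C(=O)O)[C@@]34C[C@@H](CC[C@H]3[C@]2(C(=O)O)CC[C@@H]1OC(C)=O)[C@](C)(O)C4 | intermediate
33 | CNP0183110.3 | C[C@]1(C(=O)O)[C@H]2[C@H](C(=O)O)[C@@]34C[C@@H](CC[C@H]3[C@]2(C(=O)O)CC[C@@H]1O)[C@](C)(O)C4 | target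

Total step count: 24.
Longest linear sequence: 21 steps (steps 1–6, 9–16 and 18–24).

**Steps most likely to fail**

**Step 18.**
- **Risk:** cycloaddition at the fully substituted C8 may be slow on the face that also carries the C20 ester. During that time the acyloxy ketal could be lost by exchange with acetic acid, or 24 could polymerise.
- **Fallback:** it sets out from 21 and changes the dienophile and the point at which the radical precursor is installed.
- Compound 21 is oxidised as before, and 25 is trapped with a large excess of acrolein at 40 °C. Acrolein is smaller in the endo region and more electrophilic.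
- This gives the C13 aldehyde adduct F1. Pinnick oxidation (NaClO2, NaH2PO4, 2-methyl-2-butene) gives the C13 acid F2.
- Carbodiimide coupling of F2 with 23 (DIC, DMAP) returns to the route at 26.

**Step 19.**
- **Risk:** hydrogen may transfer to the C13 radical before it rearranges, or the competing 1,2-vinyl shift (C11 from C12 to C13) may be frozen by early reduction.
- **Fallback:** it sets out from 26 and removes every hydrogen donor from the rearrangement.
- Active-ester exchange with sodium 1-oxidopyridine-2-thione in the dark gives the Barton ester F3.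
- Irradiation of F3 in dilute benzene runs the decarboxylative chain, in which the only trap is the slow addition to the thiocarbonyl group. The radicals can therefore interconvert until the most stable allyl radical is captured, as the C12 allylic 2-pyridyl sulfide F4.
- Bu3SnH with AIBN then reduces F4 through the same allyl radical and returns to the route at 27.

**Step 11.**
- **Risk:** the tetrasubstituted, push-pull C5=C6 bond may not take up hydrogen, or facial selectivity may be poor so that the cis A/B fusion forms.
- **Fallback:** it sets out from 15 and replaces steric control by hydroxyl direction.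
- Deconjugative C4-methylation of the extended enolate (K2CO3, MeI; attack anti to C20) gives the Δ5(6) 3-ketone F5.
- LiBH(s-Bu)3 then gives the Δ5(6) 3β-alcohol F6.
- Homogeneous hydrogenation with [Ir(cod)(PCy3)(py)]PF6 in CH2Cl2 delivers H2 from the β face, on which the axial homoallylic hydroxyl binds the metal. This gives the saturated alcohol with α C7 ester F7.
- DBU epimerises C6 in F7 and returns to the route at 19.

**Further compounds**

F1 | step 18 | C13 aldehyde adduct | C[C@]1(C(=O)OC)[C@H]2[C@H](C(=O)O5)[C@@]34C[C@@H](C=O)[C@@H](C=C3[C@]2(C(=O)OC)CC[C@@H]1OC(C)=O)C(=O)[C@]45OC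
F2 | step 18 | C13 acid | C[C@]1(C(=O)OC)[C@H]2[C@H](C(=O)O5)[C@@]34C[C@@H](C(=O)O)[C@@H](C=C3[C@]2(C(=O)OC)CC[C@@H]1OC(C)=O)C(=O)[C@]45OC
F3 | step 19 | Barton ester | C[C@]1(C(=O)OC)[C@H]2[C@H](C(=O)O5)[C@@]34C[C@@H](C(=O)ON6C=CC=CC6=S)[C@@H](C=C3[C@]2(C(=O)OC)CC[C@@H]1OC(C)=O)C(=O)[C@]45OC
F4 | step 19 | C12 allylic 2-pyridyl sulfide (C12 drawn α; the centre is lost on reduction) | C[C@]1(C(=O)OC)[C@H]2[C@H](C(=O)O5)[C@@]34C[C@@H]([C@@H](Sc6ccccn6)C=C3[C@]2(C(=O)OC)CC[C@@H]1OC(C)=O)C(=O)[C@]45OC
F5 | step 11 | Δ5(6) 3-ketone | C[C@]1(C(=O)OC)C2=C(C(=O)OC(C)(C)C)c3c(OC)c(OCOC)ccc3[C@]2(C(=O)OC)CCC1=O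
F6 | step 11 | Δ5(6) 3β-alcohol | C[C@]1(C(=O)OC)C2=C(C(=O)OC(C)(C)C)c3c(OC)c(OCOC)ccc3[C@]2(C(=O)OC)CC[C@@H]1O
F7 | step 11 | saturated alcohol with α C7 ester | C[C@]1(C(=O)OC)[C@H]2[C@@H](C(=O)OC(C)(C)C)c3c(OC)c(OCOC)ccc3[C@]2(C(=O)OC)CC[C@@H]1O
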